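**Plan**
- Retrosynthesis: the two carboxyl carbons C2 and C3 are rejoined, because the diacid comes from oxidative cleavage of a ring-A 3-ketone. Then O–C13 (ring C) and C9–C11 are cut. Then C5–C10 and C6–C7 of ring B are cut together as a Diels–Alder retron. Last, the open chain is cut at C3–C4, C1–C10 and C8–C9.
- Enabling feature: on cyclohexane ring B the arms CH2CO2H (on C10) and CMe2CO2H (on C5) are vicinal and cis. C2–C3 can therefore be one bond of a temporary cis-fused ring A. This ring is the four-atom tether of a 1,7,9-decatriene in which C5=C6 is the dienophile and C7=C8–C9=C10 the diene.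
- Second helper: a carbonyl carbon C21 ties O3 to C6 as a pentenolide. It activates C5=C6, permits only the cis A/B fusion, and later delivers the oxygen to C8.
- Forward order: chain assembly (carbocupration, reverse prenylation), pentenolide (ring-closing metathesis), rings A and B in one step, C8–O and C9–C11 (iodolactonisation, Giese reaction), ring C (selenoetherification), then removal of C21 (decarbonylation) and of ring A (cleavage to the diacid).
- Stereochemistry: the only external source is the isopinocampheylborane that sets carbinol C3. C3 controls C5, C6 and C10 in the cycloaddition, C6 controls C8 and C9, and C8/C9 control C13. C3, C6 and C14 are erased again.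

Key step: step 6

Remark: locants follow the labdane skeleton of the target. C13 carries O, CH3 and the vinyl group C14=C15. The chain runs C12, C11, C9. C10 carries CH3 (C20) and CH2 (C1), and C1 carries the CO2H carbon C2. C5 carries C4, and C4 carries two CH3 and the CO2H carbon C3. Then follow C6, C7 and C8, which carries CH3 (C17) and O. β is the face of C20 and α the opposite face. In the given SMILES H5 and C20 lie on the same face, and the route is built for that.

**Step 1**
Reactants: 1 2-(2-bromoethyl)-1,3-dioxolane; 2 propyne; 3 2-bromopropene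
Product: 7 2-[(3Z)-3,5-dimethylhexa-3,5-dien-1-yl]-1,3-dioxolane, via Grignard reagent 4 (not isolated), via alkylcopper 5 (not isolated), via alkenylcopper 6 (not isolated)
Conditions: Mg, THF, 25 °C; CuBr·SMe2, Et2O–SMe2, −45 °C; 2, −25 °C; then 3, ZnBr2, Pd(PPh3)4 (cat.), THF, −20 to 20 °C
Reagents that add atoms: none
Why: Normant carbocupration adds the alkylcopper syn across propyne with carbon going to the substituted alkyne carbon, so chain and copper end up cis, and the zerovalent-palladium-catalysed Negishi-type coupling with 3 keeps this geometry and fixes the (Z)-C9=C10 alkene.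

**Step 2**
Reactants: 7 2-[(3Z)-3,5-dimethylhexa-3,5-dien-1-yl]-1,3-dioxolane
Product: 8 (4Z)-4,6-dimethylhepta-4,6-dienal
Conditions: PPTS (cat.), acetone–H2O, 50 °C
Reagents that add atoms: water, O
Why: Mild acid-catalysed acetal hydrolysis should free the aldehyde C3 without protonating the diene, and no stereocentre is formed.

**Step 3**
Reactants: 8 (4Z)-4,6-dimethylhepta-4,6-dienal; 9 3-methylbuta-1,2-diene
Product: 12 (4R,7Z)-3,3,7,9-tetramethyldeca-1,7,9-trien-4-ol, via prenylborane 10 (not isolated), via borinate 11 (not isolated)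
Conditions: (−)-Ipc2BH [from (+)-α-pinene], 9, THF, −25 to 0 °C; 8, Et2O, −78 °C; NaOH, 30% H2O2, 0 to 25 °C
Reagents that add atoms: none
Why: In this Brown-type asymmetric prenylboration, hydroboration of the allene gives the prenylborane, which adds with allylic transposition through a chair-like six-membered transition state (reverse prenylation), and the isopinocampheyl groups direct attack to the aldehyde face that gives the (R)-carbinol C3 next to the new quaternary C4.

**Step 4**
Reactants: 12 (4R,7Z)-3,3,7,9-tetramethyldeca-1,7,9-trien-4-ol; 13 acryloyl chloride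
Product: 14 (4R,7Z)-3,3,7,9-tetramethyldeca-1,7,9-trien-4-yl prop-2-enoate
Conditions: Et3N, DMAP (cat.), CH2Cl2, 0 °C
Reagents that add atoms: none
Why: DMAP-catalysed O-acylation of the hindered secondary alcohol brings in C21 and C6 and leaves C3 untouched.

**Step 5**
Reactants: 14 (4R,7Z)-3,3,7,9-tetramethyldeca-1,7,9-trien-4-yl prop-2-enoate
Product: 15 (6R)-6-[(3Z)-3,5-dimethylhexa-3,5-dien-1-yl]-5,5-dimethyl-5,6-dihydro-2H-pyran-2-one
Conditions: second-generation Grubbs catalyst (cat.), toluene (dilute), 70 °C
Reagents that add atoms: none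
Why: Ring-closing metathesis of the acrylate with the monosubstituted vinyl group closes the six-membered pentenolide, while the 1,1-disubstituted and trisubstituted alkenes of the diene should be much slower partners.

**Step 6**
Reactants: 15 (6R)-6-[(3Z)-3,5-dimethylhexa-3,5-dien-1-yl]-5,5-dimethyl-5,6-dihydro-2H-pyran-2-one
Product: 16 tricyclic bridged δ-lactone (rings A/B cis-fused; 5β-H; 6β-H; 10β-CH3; bridge 3α-O–C21(=O)–C6α; C8=C9 alkene bearing C17)
Conditions: toluene (0.01 M), BHT (cat.), sealed tube, 130 °C
Reagents that add atoms: none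
Why: This is a concerted, suprafacial, normal-electron-demand intramolecular Diels–Alder reaction of the C7=C8–C9=C10 diene with the lactone-activated C5=C6 alkene, and the closest known type is the type 1 cycloaddition of (Z)-1,7,9-decatrienes that carry an acceptor on the terminal dienophile carbon, here held in a pentenolide. Ring B closes as the new cyclohexene by the [4+2] event itself, and ring A closes as a six-membered carbocycle over the four-atom tether C1–C2–C3–C4 in a chair-like array, in the fused mode because the tether is too short for the bridged one. C5 and C6 are set by C3, because the tether leaves the lactone ring at C3 and can reach only the alkene face syn to the C3–C2 bond. C10 is set by alkene geometry and tether: C1 sits on the inner (Z) position of the diene, which leaves only the transition state with C4 and the lactone carbonyl exo, so C1 and C4 become cis and C20 and H5 share one face, whereas a trans fusion would need the C3–O and C5–C6 bonds, tied in one six-membered lactone, to be diequatorial on ring A. The step needs the cycloaddition to outrun the [1,5]-hydrogen shift open to a (Z)-diene, which the acceptor carbonyl, the gem-dimethyl group and the doubly anchored dienophile should secure.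

**Step 7**
Reactants: 16 tricyclic bridged δ-lactone
Product: 18 9β-iodo γ-lactone (C21(=O)–O–C8α; 8β-CH3; 9α-H; free 3α-OH), via lithium carboxylate 17 (not isolated)
Conditions: LiOH, THF–H2O, 40 °C; then NaHCO3, I2, 0 °C, dark
Reagents that add atoms: lithium hydroxide, [Li+].[OH-]; iodine, II
Why: Saponification frees the 6α-carboxylate, and iodolactonisation then follows the pattern of cyclohex-3-enecarboxylic acids, in which the carboxylate can reach only the α face of the tertiary C8 (γ-lactone, Markovnikov), so iodine adds anti at C9 from the β face and H9 becomes α.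

**Step 8**
Reactants: 18 9β-iodo γ-lactone; 19 but-3-en-2-one
Product: 20 9β-(3-oxobutyl) γ-lactone (9α-H; free 3α-OH)
Conditions: 19 (excess), (Me3Si)3SiH (slow addition), AIBN (cat.), toluene, 80 °C
Reagents that add atoms: none
Why: In this Giese reaction the secondary C9 radical should add to the enone from the β (axial) side, because the α side is flanked by the axial C8–O and C10–C1 bonds of the locked chair, so C11 takes the place of iodine and H9 stays α.

**Step 9**
Reactants: 20 9β-(3-oxobutyl) γ-lactone; 21 ethyltriphenylphosphonium bromide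
Product: 23 9β-[(3Z)-3-methylpent-3-en-1-yl] γ-lactone (the E isomer is also expected and serves equally), via ylide 22 (not isolated)
Conditions: 21, KHMDS, THF, 0 °C; then 20, −78 to 25 °C (excess ylide for the free OH)
Reagents that add atoms: none
Why: Wittig ethylidenation takes the unhindered methyl ketone in preference to the bridged, non-enolisable lactone, and the alkene geometry does not matter because C14 loses its stereo information in step 12.

**Step 10**
Reactants: 23 9β-[(3Z)-3-methylpent-3-en-1-yl] γ-lactone
Product: 24 triol (3α-OH; 8α-OH; 6α-CH2OH; 9β side chain)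
Conditions: LiAlH4, THF, 0 to 25 °C; aqueous work-up
Reagents that add atoms: none
Why: Hydride reduction of the lactone frees the tertiary 8α-hydroxyl with its C–O bond intact and turns C21 into a hydroxymethyl group that can no longer recapture O8.

**Step 11**
Reactants: 24 triol
Product: 25 8α,13-epoxide with ring C closed (13R: 13β-CH3; 14-phenylselanyl; 3α-OH; 6α-CH2OH)
Conditions: N-(phenylselanyl)phthalimide, CSA (cat.), CH2Cl2, −78 to −20 °C
Reagents that add atoms: N-(phenylselanyl)phthalimide, O=C1c2ccccc2C(=O)N1[Se]c1ccccc1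
Why: In this 6-exo selenoetherification O8 opens the seleniranium ion anti at the tertiary C13 through a chair-like array in which the small C16 methyl takes the axial site facing the axial C17 and the bulky selenium-bearing C14 sits equatorial, which gives the 13R centre, and C8 and C9 are already fixed so only the trans B/C fusion can result.

**Step 12**
Reactants: 25 8α,13-epoxide with 14-phenylselanyl group
Product: 27 (13R)-8α,13-epoxy-6α-(hydroxymethyl)-5β-labd-14-en-3α-ol, via selenoxide 26 (not isolated)
Conditions: 30% H2O2, pyridine, THF, 0 to 25 °C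
Reagents that add atoms: none
Why: Selenoxide syn-elimination can take a hydrogen only from the C15 methyl group because C13 is quaternary, so the vinyl group forms regiospecifically and C13 is not touched.

**Step 13**
Reactants: 27 (13R)-8α,13-epoxy-6α-(hydroxymethyl)-5β-labd-14-en-3α-ol
Product: 28 (13R)-8α,13-epoxy-6α-formyl-5β-labd-14-en-3-one
Conditions: Dess–Martin periodinane, NaHCO3, CH2Cl2, 0 to 25 °C
Reagents that add atoms: none
Why: Dess–Martin oxidation converts both alcohols in one operation under buffered conditions that spare the vinyl group and the tertiary ethers, and it erases the control centre C3.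

**Step 14**
Reactants: 28 (13R)-8α,13-epoxy-6α-formyl-5β-labd-14-en-3-one
Product: 29 (13R)-8α,13-epoxy-5β-labd-14-en-3-one
Conditions: RhCl(PPh3)3 (1 equiv), toluene, 110 °C
Reagents that add atoms: none
Why: Tsuji–Wilkinson decarbonylation removes the helper carbon C21 from the secondary aldehyde and leaves C6 as CH2, while the ketone and the vinyl group on a quaternary carbon are not substrates.

**Step 15**
Reactants: 29 (13R)-8α,13-epoxy-5β-labd-14-en-3-one
Product: 31 target diacid CNP0186744.3, via diosphenol 30 (not isolated)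
Conditions: O2 (1 atm), KOtBu, tBuOH–DME, 25 °C; then 30% H2O2, KOH, MeOH–H2O, 0 to 25 °C; HCl work-up
Reagents that add atoms: dioxygen, O=O; hydrogen peroxide, OO
Why: The 4,4-dimethyl-3-ketone can enolise only towards C2, so base-mediated autoxidation gives the 2-hydroxy-1-en-3-one, and alkaline peroxide cleaves its C2–C3 bond to the two carboxyl groups (the known 2,3-seco cleavage of such ketones) without touching any stereocentre, since C5 is insulated by the quaternary C4.

**Compound list**
1 | 2-(2-bromoethyl)-1,3-dioxolane | BrCCC1OCCO1 | starting material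
2 | propyne | CC#C | starting material
3 | 2-bromopropene | C=C(C)Br | starting material
4 | [2-(1,3-dioxolan-2-yl)ethyl]magnesium bromide | Br[Mg]CCC1OCCO1 | intermediate
5 | [2-(1,3-dioxolan-2-yl)ethyl]copper | [Cu]CCC1OCCO1 | intermediate
6 | [(1Z)-4-(1,3-dioxolan-2-yl)-2-methylbut-1-en-1-yl]copper | [Cu]/C=C(C)\CCC1OCCO1 | intermediate
7 | 2-[(3Z)-3,5-dimethylhexa-3,5-dien-1-yl]-1,3-dioxolane | C=C(C)/C=C(C)\CCC1OCCO1 | intermediate
8 | (4Z)-4,6-dimethylhepta-4,6-dienal | C=C(C)/C=C(C)\CCC=O | intermediate
9 | 3-methylbuta-1,2-diene | CC(C)=C=C | starting material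
10 | (3-methylbut-2-en-1-yl)bis(isopinocampheyl)borane | CC(C)=CCB([C@@H]1C[C@@H]2C[C@H]([C@H]1C)C2(C)C)[C@@H]1C[C@@H]2C[C@H]([C@H]1C)C2(C)C | intermediate
11 | bis(isopinocampheyl)borinate of alcohol 12 | C=CC(C)(C)[C@H](OB([C@@H]1C[C@@H]2C[C@H]([C@H]1C)C2(C)C)[C@@H]1C[C@@H]2C[C@H]([C@H]1C)C2(C)C)CC/C(C)=C\C(C)=C | intermediate
12 | (4R,7Z)-3,3,7,9-tetramethyldeca-1,7,9-trien-4-ol | C=CC(C)(C)[C@H](O)CC/C(C)=C\C(C)=C | intermediate
13 | acryloyl chloride | C=CC(=O)Cl | starting material
14 | (4R,7Z)-3,3,7,9-tetramethyldeca-1,7,9-trien-4-yl prop-2-enoate | C=CC(C)(C)[C@H](OC(=O)C=C)CC/C(C)=C\C(C)=C | intermediate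
15 | (6R)-6-[(3Z)-3,5-dimethylhexa-3,5-dien-1-yl]-5,5-dimethyl-5,6-dihydro-2H-pyran-2-one | O=C1C=CC(C)(C)[C@@H](CC/C(C)=C\C(C)=C)O1 | intermediate
16 | Diels–Alder adduct: cis-fused rings A/B, 5β-H, 6β-H, 10β-CH3, δ-lactone bridge 3α-O–C21(=O)–C6α, C8=C9 | O=C1O[C@@H]2CC[C@]3(C)C=C(C)C[C@H]1[C@@H]3C2(C)C | intermediate
17 | lithium 3α-hydroxy-6α-carboxylate from opening of 16 | [Li+].[O-]C(=O)[C@H]1CC(C)=C[C@@]2(C)CC[C@@H](O)C(C)(C)[C@@H]12 | intermediate
18 | 9β-iodo γ-lactone (C21–O–C8α), 8β-CH3, 9α-H, 3α-OH | O=C1O[C@]2(C)C[C@H]1[C@@H]1C(C)(C)[C@H](O)CC[C@]1(C)[C@H]2I | intermediate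
19 | but-3-en-2-one | C=CC(C)=O | starting material
20 | 9β-(3-oxobutyl) γ-lactone, 9α-H, 3α-OH | O=C1O[C@]2(C)C[C@H]1[C@@H]1C(C)(C)[C@H](O)CC[C@]1(C)[C@H]2CCC(C)=O | intermediate
21 | ethyltriphenylphosphonium bromide | CC[P+](c1ccccc1)(c1ccccc1)c1ccccc1.[Br-] | starting material
22 | ethylidenetriphenylphosphorane | CC=P(c1ccccc1)(c1ccccc1)c1ccccc1 | intermediate
23 | 9β-[(3Z)-3-methylpent-3-en-1-yl] γ-lactone (Z isomer drawn) | O=C1O[C@]2(C)C[C@H]1[C@@H]1C(C)(C)[C@H](O)CC[C@]1(C)[C@H]2CC/C(C)=C\C | intermediate
24 | triol: 3α-OH, 8α-OH, 6α-CH2OH, 9β side chain | OC[C@H]1C[C@@](C)(O)[C@H](CC/C(C)=C\C)[C@@]2(C)CC[C@@H](O)C(C)(C)[C@@H]12 | intermediate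
25 | 8α,13-epoxide (13R) with 14-phenylselanyl group (C14 as derived from the Z alkene) | C[C@@H]([Se]c1ccccc1)[C@@]1(C)CC[C@@H]2[C@@]3(C)CC[C@@H](O)C(C)(C)[C@H]3[C@@H](CO)C[C@@]2(C)O1 | intermediate
26 | selenoxide of 25 | C[C@@H]([Se](=O)c1ccccc1)[C@@]1(C)CC[C@@H]2[C@@]3(C)CC[C@@H](O)C(C)(C)[C@H]3[C@@H](CO)C[C@@]2(C)O1 | intermediate
27 | (13R)-8α,13-epoxy-6α-(hydroxymethyl)-5β-labd-14-en-3α-ol | C=C[C@@]1(C)CC[C@@H]2[C@@]3(C)CC[C@@H](O)C(C)(C)[C@H]3[C@@H](CO)C[C@@]2(C)O1 | intermediate
28 | (13R)-8α,13-epoxy-6α-formyl-5β-labd-14-en-3-one | C=C[C@@]1(C)CC[C@@H]2[C@@]3(C)CCC(=O)C(C)(C)[C@H]3[C@@H](C=O)C[C@@]2(C)O1 | intermediate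
29 | (13R)-8α,13-epoxy-5β-labd-14-en-3-one | C=C[C@@]1(C)CC[C@@H]2[C@@]3(C)CCC(=O)C(C)(C)[C@H]3CC[C@@]2(C)O1 | intermediate
30 | (13R)-8α,13-epoxy-2-hydroxy-5β-labda-1,14-dien-3-one (diosphenol) | C=C[C@@]1(C)CC[C@@H]2[C@@]3(C)C=C(O)C(=O)C(C)(C)[C@H]3CC[C@@]2(C)O1 | intermediate
31 | CNP0186744.3, the 2,3-seco-2,3-dioic acid | C=C[C@@]1(C)CC[C@@H]2[C@@](C)(CC(=O)O)[C@@H](C(C)(C)C(=O)O)CC[C@@]2(C)O1 | target

Total step count: 15. Longest linear sequence: 15.

**Steps most likely to fail**

Step 6. The cycloaddition must join the neopentyl carbon C5 to the fully substituted diene terminus C10. It may be slower than the [1,5]-hydrogen shift or the thermal polymerisation of the (Z)-diene. The fallback sets out from 15 and replaces the thermal concerted event by a photochemical two-stage one. Visible-light triplet sensitisation of the diene with [Ir(dF(CF3)ppy)2(dtbbpy)]PF6 in MeCN should give the intramolecular [2+2] adduct of C5=C6 and C9=C10, the vinylcyclobutane F1. This adduct already holds the C5–C10 bond and the cis fusion imposed by the lactone. Heating it in toluene at 150 °C should break the weakest cyclobutane bond C6–C9, which is α to the carbonyl and allylic. The resulting pair should recombine at C7 (vinylcyclobutane to cyclohexene 1,3-shift), which comes back to the route at 16.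

Step 8. The C9 radical sits between two fully substituted carbons, so hydrogen abstraction from the silane may outrun addition to the enone (premature reduction). The fallback sets out from 18 and forms C9–C11 by a polar, stereospecific substitution. K2CO3 in MeOH should open the lactone, and the 8α-alkoxide should displace the anti iodide to give the 8α,9α-epoxy methyl ester F2. The Grignard reagent of commercial 2-(2-bromoethyl)-2-methyl-1,3-dioxolane with CuI (cat.) should open the epoxide trans-diaxially at the secondary C9 from the β face. The 8α-alkoxide then closes back on the ester to give the ketal lactone F3. Mild acid hydrolysis of the ketal comes back to the route at 20.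

Step 11. Closure of ring C forces ring B out of its preferred chair. The slow cyclisation may let the reversible seleniranium ion be captured from either alkene face (poor facial selectivity at C13) or be diverted by elimination. The fallback sets out from 20 and puts C13 under reagent control.
- Horner–Wadsworth–Emmons reaction with triethyl phosphonoacetate and NaH should give the (E)-enoate F4.
- LiAlH4 should reduce ester and lactone together to the allylic alcohol tetraol F5.
- Sharpless epoxidation with L-(+)-diethyl tartrate, Ti(OiPr)4 and tBuOOH should give the (13S,14S)-epoxide F6.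
- CSA (cat.) should trigger 6-exo opening by O8 at the tertiary C13 with inversion, giving the ring-C tetraol F7.
- 1,1'-Thiocarbonyldiimidazole should engage the 14,15-diol as the cyclic thionocarbonate F8.
- Corey–Winter olefination with P(OMe)3 at 110 °C comes back to the route at 27.

**Further compounds**
F1 | step 6 | vinylcyclobutane photoadduct (bonds C5–C10 and C6–C9; isopropenyl group on C9, either C9 epimer serves) | O=C1O[C@@H]2CC[C@]3(C)[C@@H](C(C)=C)[C@H]1[C@@H]3C2(C)C
F2 | step 8 | methyl 8α,9α-epoxy-3α-hydroxy-6α-carboxylate | COC(=O)[C@H]1C[C@@]2(C)O[C@H]2[C@@]3(C)CC[C@@H](O)C(C)(C)[C@@H]13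
F3 | step 8 | ethylene ketal of keto lactone 20 | O=C1O[C@]2(C)C[C@H]1[C@@H]1C(C)(C)[C@H](O)CC[C@]1(C)[C@H]2CCC1(C)OCCO1
F4 | step 11 | (13E)-ethyl enoate of the γ-lactone | O=C1O[C@]2(C)C[C@H]1[C@@H]1C(C)(C)[C@H](O)CC[C@]1(C)[C@H]2CC/C(C)=C/C(=O)OCC
F5 | step 11 | (13E)-allylic alcohol tetraol | OC[C@H]1C[C@@](C)(O)[C@H](CC/C(C)=C/CO)[C@@]2(C)CC[C@@H](O)C(C)(C)[C@@H]12
F6 | step 11 | (13S,14S)-13,14-epoxy tetraol | OC[C@H]1C[C@@](C)(O)[C@H](CC[C@]3(C)O[C@H]3CO)[C@@]2(C)CC[C@@H](O)C(C)(C)[C@@H]12
F7 | step 11 | (13R)-8α,13-epoxide with 14,15-diol, 3α-OH and 6α-CH2OH | OC[C@H](O)[C@@]1(C)CC[C@@H]2[C@@]3(C)CC[C@@H](O)C(C)(C)[C@H]3[C@@H](CO)C[C@@]2(C)O1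
F8 | step 11 | 14,15-cyclic thionocarbonate of F7 | S=C1OC[C@@H]([C@@]2(C)CC[C@@H]3[C@@]4(C)CC[C@@H](O)C(C)(C)[C@H]4[C@@H](CO)C[C@@]3(C)O2)O1
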